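## Retrosynthetic overview

- Ring numbering of 17: C1(=O), C2(OH), C3(C19H39), C4(=O), C5(OMe), C6(H). The plan rests on C3 of this single six-membered carbocycle. The chain carbon is flanked by two oxygen-bearing carbons, C2 and C4. This is the pattern left when a chain-substituted ynol ether (C3≡C2–O) bonds through C3 to a ketene carbonyl carbon (C4).
- 17 ⇐ 16 by Si–O cleavage at the C2 oxygen. 16 ⇐ 15 by oxidation of C1–H, which lies para to the free C4–OH.
- 15 ⇐ diazoketone 3 (C4, C1, C6, C5) + siloxyalkyne 10 (C3, C2). The sequence is a Wolff shift (C1–C6), a [2+2] addition (C3–C4, C1–C2), a four-electron opening of C4–C1, and a six-electron closure (C4–C5). This is the only ring formation of the route.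
- 3 ⇐ enone 1 by diazo transfer. 10 ⇐ ester 4 + CH2Br2 5 + i-Pr3SiCl 6, through one-carbon homologation to an ynolate and O-silylation.

Key step: step 3

Remark: the target has no stereocentre and no stereogenic double bond, so nothing needs to be controlled beyond regiochemistry. The side chain is counted as nonadecyl (19 carbons).

## Route

Step 1
Reactants: 1 (E)-4-methoxybut-3-en-2-one
Product: 3 (E)-1-diazo-4-methoxybut-3-en-2-one, via trifluoroacetyl diketone 2 (not isolated)
Conditions: LiN(SiMe3)2, THF, −78 °C; CF3CO2CH2CF3, −78 °C; brief cold 5% aq HCl/Et2O wash, crude 2 taken on at once; MsN3, Et3N, H2O (1 equiv), MeCN, rt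
Reagents that add atoms: methanesulfonyl azide, CS(=O)(=O)N=[N+]=[N-] (two nitrogens); 2,2,2-trifluoroethyl trifluoroacetate, O=C(OCC(F)(F)F)C(F)(F)F (trifluoroacetyl group, held only in 2)
Why: The methyl group is the only enolisable site, so kinetic enolisation, Claisen-type trifluoroacetylation and Regitz-type diazo transfer with loss of the activating acyl group (detrifluoroacetylative diazo transfer) should give the α′-diazo enone without touching the C=C bond, and the short cold work-up keeps 2 from cyclising to a pyranone by loss of methanol.

Step 2
Reactants: 4 ethyl icosanoate; 5 dibromomethane; 6 chlorotriisopropylsilane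
Product: 10 1-(triisopropylsilyloxy)henicos-1-yne, via dibromomethyllithium 7 (not isolated), via lithium dibromoenolate 8 (not isolated), via lithium ynolate 9 (not isolated)
Conditions: 5, lithium 2,2,6,6-tetramethylpiperidide, THF, −78 °C; 4 in THF; n-BuLi, −78 °C → rt; 6, −78 °C → rt
Reagents that add atoms: dibromomethane 5, BrCBr (one carbon); chlorotriisopropylsilane 6, CC(C)[Si](Cl)(C(C)C)C(C)C; lithium 2,2,6,6-tetramethylpiperidide, [Li]N1C(C)(C)CCCC1(C)C (lithium, held only in 7 to 9)
Why: Kowalski ester homologation: 7 is acylated by 4, the dibromoketone is enolised to 8, Br/Li exchange sets off a 1,2-shift of the nonadecyl group from the former ester carbon to the carbenoid carbon with loss of LiBr to give ynolate 9, and a bulky silyl chloride is known to take the oxygen rather than the carbon end of such ynolates.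

Step 3
Reactants: 3 (E)-1-diazo-4-methoxybut-3-en-2-one; 10 1-(triisopropylsilyloxy)henicos-1-yne
Product: 15 6-methoxy-2-nonadecyl-3-(triisopropylsilyloxy)phenol, via vinylketene 11 (not isolated), via vinylcyclobutenone 12 (not isolated), via dienylketene 13 (not isolated), via cyclohexadienone 14 (not isolated)
Conditions: hν (254 nm, quartz), degassed ClCH2CH2Cl, rt, slight excess of 10; then PhMe, 110 °C
Reagents that add atoms: none
Why: Light expels N2 from 3 and the methoxyvinyl group shifts to the carbene carbon (photo-Wolff rearrangement, C1–C6) to give vinylketene 11, whose carbonyl carbon C4 is attacked by the nucleophilic chain-bearing carbon C3 of the silyl ynol ether while C2 closes onto C1, so a [2+2] cycloaddition gives cyclobutenone 12. Light or heat opens 12 in a reversible four-electron electrocyclic step that cuts the old C4–C1 bond, and only the isomer 13 with the ketene and methoxyvinyl arms cis can react further, so the unproductive isomer returns through 12. The one ring of the target is closed by a six-electron disrotatory electrocyclisation of 13 (C4–C5, ketene carbon onto the methoxy-bearing terminus), and enolisation of dienone 14 makes the sequence irreversible. This is the diazoketone version of the Danheiser benzannulation, which is established with triisopropylsilyloxyalkynes as the two-carbon partner. No stereocentre survives, because the sp3 ring carbons of 12 and 14 are transient and the alkene geometry of 3 is erased on aromatisation. The one selectivity needed is the orientation of the [2+2] step, and it is fixed by the polarisation of 10 (oxygen pushes electron density onto C3) meeting the electrophilic ketene carbon, which puts the chain ortho to the new phenol and the silyloxy group meta to it.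

Step 4
Reactants: 15 6-methoxy-2-nonadecyl-3-(triisopropylsilyloxy)phenol
Product: 16 5-methoxy-3-nonadecyl-2-(triisopropylsilyloxy)cyclohexa-2,5-diene-1,4-dione
Conditions: (KSO3)2NO (2.5 equiv), MeN(n-C8H17)3Cl (cat.), aq KH2PO4, CH2Cl2–H2O, rt
Reagents that add atoms: potassium nitrosodisulfonate, [K+].[K+].[O]N(S(=O)(=O)[O-])S(=O)(=O)[O-] (one oxygen)
Why: Teuber oxidation: hydrogen abstraction from the free phenol gives an aryloxyl radical that couples with a second nitrosodisulfonate radical at the only unsubstituted para carbon (C1) and loses imidodisulfonate to give the para-quinone, while both ortho positions are blocked, the two ethers are inert, and the ammonium salt carries the oxidant into the organic phase where the waxy substrate dissolves.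

Step 5
Reactants: 16 5-methoxy-3-nonadecyl-2-(triisopropylsilyloxy)cyclohexa-2,5-diene-1,4-dione
Product: 17 Irisoquin-C, 2-hydroxy-5-methoxy-3-nonadecylcyclohexa-2,5-diene-1,4-dione
Conditions: HF·pyridine, THF, 0 °C → rt
Reagents that add atoms: none
Why: Fluoride-driven Si–O cleavage is easy here because the silyl group sits on the oxygen of a vinylogous carboxylic acid, and the mildly acidic medium spares the C5 methoxy group (a vinylogous ester) from base-induced exchange.

## Compound list

1 | (E)-4-methoxybut-3-en-2-one | CO/C=C/C(C)=O | starting material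
2 | (E)-1,1,1-trifluoro-6-methoxyhex-5-ene-2,4-dione | CO/C=C/C(=O)CC(=O)C(F)(F)F | intermediate
3 | (E)-1-diazo-4-methoxybut-3-en-2-one | CO/C=C/C(=O)C=[N+]=[N-] | intermediate
4 | ethyl icosanoate | CCCCCCCCCCCCCCCCCCCC(=O)OCC | starting material
5 | dibromomethane | BrCBr | starting material
6 | chlorotriisopropylsilane | CC(C)[Si](Cl)(C(C)C)C(C)C | starting material
7 | dibromomethyllithium | [Li]C(Br)Br | intermediate
8 | lithium 1,1-dibromohenicos-1-en-2-olate | CCCCCCCCCCCCCCCCCCCC([O-])=C(Br)Br.[Li+] | intermediate
9 | lithium henicos-1-yn-1-olate | CCCCCCCCCCCCCCCCCCCC#C[O-].[Li+] | intermediate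
10 | 1-(triisopropylsilyloxy)henicos-1-yne | CCCCCCCCCCCCCCCCCCCC#CO[Si](C(C)C)(C(C)C)C(C)C | intermediate
11 | (E)-4-methoxybuta-1,3-dien-1-one | CO/C=C/C=C=O | intermediate
12 | 4-[(E)-2-methoxyethenyl]-2-nonadecyl-3-(triisopropylsilyloxy)cyclobut-2-en-1-one (racemic, transient sp3 carbon) | CCCCCCCCCCCCCCCCCCCC1=C(O[Si](C(C)C)(C(C)C)C(C)C)C(/C=C/OC)C1=O | intermediate
13 | (3E,5E)-6-methoxy-2-nonadecyl-3-(triisopropylsilyloxy)hexa-1,3,5-trien-1-one (ketene and methoxyvinyl arms cis) | CCCCCCCCCCCCCCCCCCCC(=C=O)/C(O[Si](C(C)C)(C(C)C)C(C)C)=C\C=C\OC | intermediate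
14 | 6-methoxy-2-nonadecyl-3-(triisopropylsilyloxy)cyclohexa-2,4-dien-1-one (racemic, transient sp3 carbon) | CCCCCCCCCCCCCCCCCCCC1=C(O[Si](C(C)C)(C(C)C)C(C)C)C=CC(OC)C1=O | intermediate
15 | 6-methoxy-2-nonadecyl-3-(triisopropylsilyloxy)phenol | CCCCCCCCCCCCCCCCCCCc1c(O)c(OC)ccc1O[Si](C(C)C)(C(C)C)C(C)C | intermediate
16 | 5-methoxy-3-nonadecyl-2-(triisopropylsilyloxy)cyclohexa-2,5-diene-1,4-dione | CCCCCCCCCCCCCCCCCCCC1=C(O[Si](C(C)C)(C(C)C)C(C)C)C(=O)C=C(OC)C1=O | intermediate
17 | Irisoquin-C, 2-hydroxy-5-methoxy-3-nonadecylcyclohexa-2,5-diene-1,4-dione | CCCCCCCCCCCCCCCCCCCC1=C(O)C(=O)C=C(OC)C1=O | target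

## Step count and risks

Total step count: 5.

Longest linear sequence: 4 steps (1 → 3 → 15 → 16 → 17, or 4 → 10 → 15 → 16 → 17).

### Step 3

**What may go wrong**
- The methoxyvinyl diazoketone may photoisomerise or decay.
- The vinylketene may dimerise, or be captured by the phenol already formed (O-acylation), faster than it adds to the alkyne.
- Conversion may stall at the cyclobutenone stage.
- The electron-rich arene may degrade under prolonged irradiation.

**Fallback**
- The fallback sets out from 4 and comes back at 17. It attaches the chain to a ready-made quinone by a radical reaction.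
- Ester 4 is saponified (LiOH, THF–MeOH–H2O, 50 °C, then acid) to icosanoic acid F1.
- F1 is coupled with H2O2 by dicyclohexylcarbodiimide (CH2Cl2, 0 °C) to diicosanoyl peroxide F2.
- F2 is heated with commercial 2,5-dihydroxy-1,4-benzoquinone (O=C1C=C(O)C(=O)C=C1O) in AcOH at about 95 °C. Each acyloxy unit that fragments loses one carbon as CO2, which turns the C20 acid into nonadecyl radicals.
- These radicals add to an open ring position (radical alkylation of a hydroxyquinone by a diacyl peroxide) to give 2,5-dihydroxy-3-nonadecylcyclohexa-2,5-diene-1,4-dione F3.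
- Acid-catalysed methanolysis (MeOH, cat. H2SO4, reflux) is a vinylogous Fischer esterification. It should take the less hindered hydroxyl next to C6–H and give 17.

### Step 4

**What may go wrong**
- Attack at C1 may be slow, because the neighbouring triisopropylsilyloxy group shields it.
- Contact between the aqueous oxidant and the waxy substrate may be poor.
- The silyl group may be lost early.
- Ortho attack with loss of the methoxy group is possible.

**Fallback**
- The fallback sets out from 15 and comes back at 17. It reverses the order of the last two operations and changes the kind of oxidant.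
- Bu4NF (THF, 0 °C) frees 4-methoxy-2-nonadecylbenzene-1,3-diol F4.
- F4 is oxidised in one phase with O2 (1 atm) and Co(salen) (cat.) in DMF–THF at rt.
- C1 is then unhindered. It is the only open position para to one hydroxyl and ortho to the other.
- The para- and ortho-quinone forms that could arise are tautomers of the same hydroxyquinone, so the outcome should be 17 in either case.

### Step 2

**What may go wrong**
- The long-chain ester may precipitate at −78 °C while the thermally fragile carbenoid decays.
- The rearrangement of the bromo-lithio enolate may be incomplete.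
- Silylation may occur on carbon to give a silylketene.

**Fallback**
- The fallback sets out from 4 and comes back at ynolate 9, and so at 10. It makes the ynolate by oxidation of an acetylide instead of by rearrangement.
- LiAlH4 (THF, 0 °C → rt) gives icosan-1-ol F5.
- Dess–Martin periodinane (CH2Cl2, rt) gives icosanal F6.
- Dimethyl (1-diazo-2-oxopropyl)phosphonate with K2CO3 in MeOH–THF (Ohira–Bestmann homologation) gives henicos-1-yne F7.
- Deprotonation with n-BuLi and oxygen transfer from t-BuOOLi (made from t-BuOOH and LiN(SiMe3)2; THF, −78 → 0 °C) gives 9.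
- 9 is silylated on oxygen with i-Pr3SiOTf to give 10.

## Further compounds

F1 | step 3 | icosanoic acid | CCCCCCCCCCCCCCCCCCCC(=O)O
F2 | step 3 | diicosanoyl peroxide | CCCCCCCCCCCCCCCCCCCC(=O)OOC(=O)CCCCCCCCCCCCCCCCCCC
F3 | step 3 | 2,5-dihydroxy-3-nonadecylcyclohexa-2,5-diene-1,4-dione | CCCCCCCCCCCCCCCCCCCC1=C(O)C(=O)C=C(O)C1=O
F4 | step 4 | 4-methoxy-2-nonadecylbenzene-1,3-diol | CCCCCCCCCCCCCCCCCCCc1c(O)c(OC)ccc1O
F5 | step 2 | icosan-1-ol | CCCCCCCCCCCCCCCCCCCCO
F6 | step 2 | icosanal | CCCCCCCCCCCCCCCCCCCC=O
F7 | step 2 | henicos-1-yne | CCCCCCCCCCCCCCCCCCCC#C
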